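**Retrosynthetic overview**

- Target 34 ← phenol desilylation ← hydroxyl-directed epoxidation of a C1=C2 alkene ← Corey–Winter olefination of a 1β,2β-diol ← C5 ester ← 1,3-anti reduction at C5 ← Li/NH3 reduction of a C3a=C4–C5=O enone ← methyl addition to the C7 ketone of cycloadduct 19.
- Feature: in the seven-membered ring (C3a, C4, C5, C6, C7, C8, C8a) the unit C6–C7–C8 carries oxygen on its central carbon C7 and is bonded to C5 and C8a. These are the ends of the four-carbon unit C8a–C3a–C4–C5 that sits on the five-membered ring (C1, C2, C3, C3a, C8a): the pattern of a 2-oxyallyl cation added across a diene.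
- Key disconnection: C8–C8a and C5–C6, a [4+3] cycloaddition of the 2-silyloxyallyl cation from 16 with silyl dienol ether 14; the C1,C2 acetonide of 14 steers the face of attack at C8a.
- Diene 14 ← aldehyde 13 ← hydroboration of diene 11 ← ring-closing enyne metathesis of 10 ← epoxide alkynylation ← kinetic-resolution epoxidation of dienol 3.
- Ring order: five-membered carbocycle (step 6), seven-membered ring (step 11), oxirane (step 22); the dioxolane is temporary (step 5 to step 19).

Key step: step 11

Remark: positions follow the hydroazulene numbering used above and β is the face of H-8a. Enolisation in step 9 is assumed to give mainly the (E)-dienol ether; any (Z)-isomer should converge in step 11, because C5 is oxidised in step 14.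

**Route**

Step 1
Reactants: 1 methacrolein; 2 vinylmagnesium bromide
Product: 3 racemic 2-methylpenta-1,4-dien-3-ol
Conditions: THF, −78 → 0 °C; aq. NH4Cl
Reagents that add atoms: none
Why: Grignard 1,2-addition to the aldehyde is fast at low temperature, so the bis-allylic alcohol should form without conjugate addition.

Step 2
Reactants: 3 racemic 2-methylpenta-1,4-dien-3-ol
Product: 4 (1R)-1-[(2S)-2-methyloxiran-2-yl]prop-2-en-1-ol
Conditions: Ti(O-i-Pr)4 (10 mol %), D-(−)-diisopropyl tartrate (15 mol %), t-BuOOH (0.45 equiv), 4 Å molecular sieves, CH2Cl2, −20 °C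
Reagents that add atoms: tert-butyl hydroperoxide CC(C)(C)OO
Why: Sharpless kinetic-resolution epoxidation: with the D-(−)-tartrate the (R)-alcohol should react fast at its more nucleophilic 1,1-disubstituted alkene to give the erythro epoxy alcohol, which fixes C1 (R) and C2 (S), while the (S)-alcohol and the vinyl group are left and the former is separated.

Step 3
Reactants: 4 (1R)-1-[(2S)-2-methyloxiran-2-yl]prop-2-en-1-ol
Product: 5 triethylsilyl ether of 4
Conditions: Et3SiCl, imidazole, CH2Cl2, 0 °C
Reagents that add atoms: chlorotriethylsilane CC[Si](Cl)(CC)CC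
Why: Routine silylation of a secondary alcohol, so that the hydroxyl does not consume acetylide and Lewis acid in step 4.

Step 4
Reactants: 5 triethylsilyl ether of 4; 6 3-methylbut-1-yne
Product: 8 (3R,4S)-4,8-dimethyl-3-(triethylsilyloxy)non-1-en-6-yn-4-ol, via lithium 3-methylbut-1-ynide 7 (not isolated)
Conditions: 6, n-BuLi, THF, −78 °C; BF3·OEt2, then 5, −78 °C; aq. NaHCO3
Reagents that add atoms: none
Why: BF3-promoted alkynylation of an epoxide (Yamaguchi-type opening): the acetylide should attack the unsubstituted oxirane carbon in an SN2 manner, which attaches C3 and leaves the C2 carbinol centre untouched.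

Step 5
Reactants: 8 (3R,4S)-4,8-dimethyl-3-(triethylsilyloxy)non-1-en-6-yn-4-ol
Product: 10 (4S,5R)-2,2,4-trimethyl-4-(4-methylpent-2-yn-1-yl)-5-vinyl-1,3-dioxolane, via enyne diol 9 (not isolated)
Conditions: p-TsOH·H2O (5 mol %), MeOH, rt; concentrate; 2,2-dimethoxypropane, acetone, rt; Et3N
Reagents that add atoms: 2,2-dimethoxypropane COC(C)(C)OC
Why: Acid methanolysis of the triethylsilyl ether followed by transketalisation should give the dioxolane, in which the erythro diol places the vinyl and propargyl arms cis and thus close for ring closure.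

Step 6
Reactants: 10 (4S,5R)-2,2,4-trimethyl-4-(4-methylpent-2-yn-1-yl)-5-vinyl-1,3-dioxolane
Product: 11 (3aS,6aR)-2,2,3a-trimethyl-5-(3-methylbut-1-en-2-yl)-4,6a-dihydro-3aH-cyclopenta[d][1,3]dioxole (diene C8a=C3a–C4(i-Pr)=C5H2)
Conditions: second-generation Grubbs catalyst (5 mol %), ethylene (1 atm), CH2Cl2, 40 °C
Reagents that add atoms: none
Why: Ring-closing enyne metathesis in the exo mode: the ruthenium alkylidene formed at the vinyl group should add to the alkyne, close the five-membered ring with the C8a=C3a alkene and leave the isopropyl-bearing alkyne carbon as the exocyclic C4=C5 methylene, with no stereocentre touched.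

Step 7
Reactants: 11 semicyclic diene
Product: 12 3-methyl-2-[(3aS,6aR)-2,2,3a-trimethyl-4,6a-dihydro-3aH-cyclopenta[d][1,3]dioxol-5-yl]butan-1-ol (both C4 epimers)
Conditions: 9-borabicyclo[3.3.1]nonane, THF, 0 → 50 °C; then NaOH, H2O2, 0 °C
Reagents that add atoms: hydrogen peroxide OO
Why: Hydroboration–oxidation: the bulky borane should add only to the terminal 1,1-disubstituted alkene with boron on C5 and leave the trisubstituted ring alkene, and the C4 centre formed as a mixture becomes sp2 again in step 9.

Step 8
Reactants: 12 primary alcohol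
Product: 13 3-methyl-2-[(3aS,6aR)-2,2,3a-trimethyl-4,6a-dihydro-3aH-cyclopenta[d][1,3]dioxol-5-yl]butanal (both C4 epimers)
Conditions: Dess–Martin periodinane, NaHCO3, CH2Cl2, 0 °C
Reagents that add atoms: none
Why: Dess–Martin oxidation under buffered, non-basic conditions should give the β,γ-unsaturated aldehyde without moving the ring alkene into conjugation.

Step 9
Reactants: 13 aldehyde
Product: 14 (E)-tert-butyldimethylsilyl dienol ether of 13 (diene C8a=C3a–C4(i-Pr)=C5H–OSi; 1,2-acetonide)
Conditions: t-BuMe2SiOTf, Et3N, CH2Cl2, −78 → 0 °C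
Reagents that add atoms: tert-butyldimethylsilyl trifluoromethanesulfonate CC(C)(C)[Si](C)(C)OS(=O)(=O)C(F)(F)F
Why: Soft enolisation with silyl triflate and amine of an aldehyde that has a single, doubly activated α-hydrogen can only give the C4=C5 enol ether conjugated with C3a=C8a, and the (E)-isomer, with the silyloxy group turned away from the ring, should predominate because it keeps the diene planar.

Step 10
Reactants: 15 chloroacetone
Product: 16 3-chloro-2-(trimethylsilyloxy)propene
Conditions: LiN(i-Pr)2, Me3SiCl (internal quench), THF, −78 °C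
Reagents that add atoms: chlorotrimethylsilane C[Si](C)(C)Cl
Why: Kinetic enolisation of the methyl ketone by a hindered amide at the unhindered methyl group with in situ O-silylation should give the less substituted silyl enol ether before equilibration or self-condensation can occur.

Step 11
Reactants: 14 silyl dienol ether; 16 3-chloro-2-(trimethylsilyloxy)propene
Product: 19 hydroazulenone cycloadduct (C7 ketone; C3a=C4 alkene; 5α-silyloxy; 1β,2β-acetonide; 8aβ-H), via 2-(trimethylsilyloxy)allyl perchlorate 17 (not isolated), via C8a-alkylated silyloxocarbenium perchlorate 18 (not isolated)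
Conditions: AgClO4 (1.5 equiv), 16 (1.5 equiv), 2,6-di-tert-butyl-4-methylpyridine (0.2 equiv), CH3NO2–CH2Cl2, −30 → 0 °C, dark; aq. NaHCO3
Reagents that add atoms: none
Why: Silver-assisted ionisation of 16 gives the 2-silyloxyallyl cation 17, which the dienol ether attacks at C8a, its vinylogous nucleophilic terminus, to give the C5 silyloxocarbenium ion 18; the silyl enol ether carbon C6 then bonds to C5 and loss of the trimethylsilyl group to perchlorate unveils the C7 ketone, so that C8–C8a and C5–C6 form in one strongly asynchronous [4+3] union. The closest known reaction type is the [4+3] cycloaddition of 2-oxyallyl cations, generated from 2-silyloxyallyl halides by silver salts, with 1,3-dienes. The seven-membered ring is closed by a 7-(enolendo)-exo-trig attack of the enol ether on the oxocarbenium carbon, whereas the alternative bond to C3a would be a disfavoured 5-(enolendo) closure that builds a quaternary centre. C8a is set by approach of the cation to the convex α face of the cis-fused cyclopentene–dioxolane, anti to the oxygens on C1 and C2, and the 5α-silyloxy centre follows from suprafacial bonding to the (E)-dienol ether but is erased in step 14. The step needs attack at C8a and not at C4, which the isopropyl group on C4 and the extended conjugation should secure, and it needs the dienol ether to survive until it is alkylated, which the hindered pyridine buffer, the aprotic medium and the low temperature are meant to secure.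

Step 12
Reactants: 19 cycloadduct ketone
Product: 20 tertiary alcohol (7α-hydroxy; 7β-methyl; 5α-silyloxy; C3a=C4 alkene; acetonide)
Conditions: MeMgBr, CeCl3 (anhydrous), THF, −78 °C; aq. NH4Cl
Reagents that add atoms: methylmagnesium bromide C[Mg]Br
Why: Organocerium 1,2-addition suppresses enolisation and loss of the β-silyloxy group, and allylic 1,2-strain with the C4 isopropyl group should hold the 5α-silyloxy group pseudoaxial, so that the methyl group enters C7 from the β face.

Step 13
Reactants: 20 tertiary alcohol
Product: 21 5α,7α-diol (C3a=C4 alkene; acetonide)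
Conditions: n-Bu4NF, THF, 0 °C → rt; aq. NH4Cl
Reagents that add atoms: none
Why: Fluoride cleavage of the secondary silyl ether; no carbonyl group is present at this stage, so the basic medium has nothing to eliminate.

Step 14
Reactants: 21 diol
Product: 22 enone (C3a=C4–C5=O; 7α-hydroxy; 7β-methyl; acetonide)
Conditions: Dess–Martin periodinane, NaHCO3, CH2Cl2, 0 °C → rt
Reagents that add atoms: none
Why: Oxidation of the allylic secondary alcohol, with the tertiary C7 alcohol inert, removes the C5 centre formed in step 11 and gives the enone needed for the reduction.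

Step 15
Reactants: 22 enone
Product: 24 trans-fused ketone (3aα-H; 8aβ-H; 4α-isopropyl; C5 ketone; 7α-hydroxy; acetonide), via lithium enolate 23 (not isolated)
Conditions: Li, NH3(l)–THF, t-BuOH (1 equiv), −78 °C, 10 min; isoprene, then solid NH4Cl
Reagents that add atoms: none
Why: Dissolving-metal conjugate reduction: the β-carbon C3a should be protonated on the convex α face of the cyclopentane–dioxolane unit, which gives the trans ring fusion, and enolate 23 should then be protonated axially at C4 so that the isopropyl group takes the equatorial α position, also the thermodynamically favoured one, while the short time at −78 °C guards the tertiary β-hydroxy ketone against retro-aldol cleavage.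

Step 16
Reactants: 24 trans-fused ketone
Product: 25 5β,7α-diol (4α-isopropyl; trans ring fusion; acetonide)
Conditions: Me4NBH(OAc)3, MeCN–AcOH, −25 °C
Reagents that add atoms: none
Why: Evans–Saksena hydroxyl-directed reduction: the triacetoxyborohydride should bind the 7α-hydroxyl and deliver hydride to the α face of the C5 ketone, giving the 1,3-anti diol with the 5β-hydroxyl.

Step 17
Reactants: 26 4-hydroxybenzoic acid
Product: 28 4-(tert-butyldimethylsilyloxy)benzoic acid, via bis-silylated ester 27 (not isolated)
Conditions: t-BuMe2SiCl (2.2 equiv), imidazole, DMF, rt; then AcOH–H2O–THF, rt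
Reagents that add atoms: tert-butyldimethylsilyl chloride CC(C)(C)[Si](C)(C)Cl
Why: Exhaustive silylation followed by selective hydrolysis of the labile silyl ester should leave the aryl silyl ether, which keeps the phenol from being acylated in step 18.

Step 18
Reactants: 25 5β,7α-diol; 28 4-(tert-butyldimethylsilyloxy)benzoic acid
Product: 29 5β-[4-(tert-butyldimethylsilyloxy)benzoate] (7α-hydroxy; acetonide)
Conditions: N,N'-dicyclohexylcarbodiimide, 4-(dimethylamino)pyridine (0.2 equiv), CH2Cl2, 0 °C → rt
Reagents that add atoms: none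
Why: Steglich esterification should acylate the secondary equatorial C5 hydroxyl with retention, while the tertiary C7 hydroxyl does not react.

Step 19
Reactants: 29 ester acetonide
Product: 30 1β,2β,7α-triol 5β-ester
Conditions: AcOH–H2O (4:1), 45 °C
Reagents that add atoms: none
Why: Mild acid hydrolysis of the acetonide, which the benzoate, the aryl silyl ether and the tertiary alcohol should tolerate.

Step 20
Reactants: 30 triol
Product: 31 1β,2β-cyclic thionocarbonate (7α-hydroxy free)
Conditions: 1,1'-thiocarbonyldiimidazole, 4-(dimethylamino)pyridine (cat.), toluene, 80 °C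
Reagents that add atoms: 1,1'-thiocarbonyldiimidazole S=C(n1ccnc1)n1ccnc1
Why: First stage of the Corey–Winter olefination: the cis-1,2-diol on the five-membered ring should close to the cyclic thionocarbonate, while the isolated tertiary C7 hydroxyl cannot form a ring and stays free.

Step 21
Reactants: 31 thionocarbonate
Product: 32 C1=C2 alkene (2-methylcyclopentene ring; 7α-hydroxy; 5β-ester)
Conditions: 1,3-dimethyl-2-phenyl-1,3,2-diazaphospholidine, THF, 40 °C
Reagents that add atoms: none
Why: Corey–Winter olefination: desulfurisation by the phosphorus reagent and loss of CO2 in a stereospecific syn-elimination can only give the ring alkene C1=C2 from the cis-fused thionocarbonate.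

Step 22
Reactants: 32 alkene
Product: 33 1α,2α-epoxide (aryl silyl ether of the target)
Conditions: VO(acac)2 (5 mol %), t-BuOOH, CH2Cl2, 0 °C → rt
Reagents that add atoms: tert-butyl hydroperoxide CC(C)(C)OO
Why: Hydroxyl-directed vanadium-catalysed epoxidation: the peroxide is activated on vanadium bound to the 7α-hydroxyl, a bis-homoallylic alcohol whose C8 arm lies on the α side of the cyclopentene, and should be delivered to the α face of C1=C2, while undirected epoxidation of an isolated alkene by this system is slow.

Step 23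
Reactants: 33 silyl-protected epoxide
Product: 34 target CNP0245441.1
Conditions: n-Bu4NF, AcOH (1:1), THF, 0 °C
Reagents that add atoms: none
Why: Buffered fluoride should remove the aryl silyl ether within minutes and leave the ester, the epoxide and the tertiary alcohol untouched.

**Compound list**

1 | methacrolein | CC(=C)C=O | starting material
2 | vinylmagnesium bromide | C=C[Mg]Br | starting material
3 | racemic 2-methylpenta-1,4-dien-3-ol | C=CC(O)C(C)=C | intermediate
4 | (1R)-1-[(2S)-2-methyloxiran-2-yl]prop-2-en-1-ol | C=C[C@@H](O)[C@]1(C)CO1 | intermediate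
5 | triethyl{[(1R)-1-[(2S)-2-methyloxiran-2-yl]prop-2-en-1-yl]oxy}silane | C=C[C@@H](O[Si](CC)(CC)CC)[C@]1(C)CO1 | intermediate
6 | 3-methylbut-1-yne | CC(C)C#C | starting material
7 | lithium 3-methylbut-1-ynide (not isolated) | CC(C)C#C[Li] | intermediate
8 | (3R,4S)-4,8-dimethyl-3-(triethylsilyloxy)non-1-en-6-yn-4-ol | C=C[C@@H](O[Si](CC)(CC)CC)[C@@](C)(O)CC#CC(C)C | intermediate
9 | (3R,4S)-4,8-dimethylnon-1-en-6-yne-3,4-diol (not isolated) | C=C[C@@H](O)[C@@](C)(O)CC#CC(C)C | intermediate
10 | (4S,5R)-2,2,4-trimethyl-4-(4-methylpent-2-yn-1-yl)-5-vinyl-1,3-dioxolane | C=C[C@H]1OC(C)(C)O[C@@]1(C)CC#CC(C)C | intermediate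
11 | (3aS,6aR)-2,2,3a-trimethyl-5-(3-methylbut-1-en-2-yl)-4,6a-dihydro-3aH-cyclopenta[d][1,3]dioxole | C=C(C(C)C)C1=C[C@H]2OC(C)(C)O[C@@]2(C)C1 | intermediate
12 | 3-methyl-2-[(3aS,6aR)-2,2,3a-trimethyl-4,6a-dihydro-3aH-cyclopenta[d][1,3]dioxol-5-yl]butan-1-ol, both C4 epimers | OCC(C(C)C)C1=C[C@H]2OC(C)(C)O[C@@]2(C)C1 | intermediate
13 | 3-methyl-2-[(3aS,6aR)-2,2,3a-trimethyl-4,6a-dihydro-3aH-cyclopenta[d][1,3]dioxol-5-yl]butanal, both C4 epimers | O=CC(C(C)C)C1=C[C@H]2OC(C)(C)O[C@@]2(C)C1 | intermediate
14 | (E)-tert-butyldimethylsilyl dienol ether of 13 (precursor of the key step) | CC(C)/C(=C\O[Si](C)(C)C(C)(C)C)C1=C[C@H]2OC(C)(C)O[C@@]2(C)C1 | intermediate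
15 | chloroacetone | CC(=O)CCl | starting material
16 | 3-chloro-2-(trimethylsilyloxy)propene | C=C(CCl)O[Si](C)(C)C | intermediate
17 | 2-(trimethylsilyloxy)allyl perchlorate (not isolated) | C=C(O[Si](C)(C)C)[CH2+].[O-]Cl(=O)(=O)=O | intermediate
18 | C8a-alkylated C5 silyloxocarbenium perchlorate (not isolated) | CC(C)C(C=[O+][Si](C)(C)C(C)(C)C)=C1C[C@]2(C)OC(C)(C)O[C@@H]2[C@H]1CC(=C)O[Si](C)(C)C.[O-]Cl(=O)(=O)=O | intermediate
19 | hydroazulenone cycloadduct: C7 ketone, C3a=C4 alkene, 5α-(tert-butyldimethylsilyloxy), 1β,2β-acetonide, 8aβ-H (product of the key step) | CC(C)C1=C2C[C@]3(C)OC(C)(C)O[C@@H]3[C@H]2CC(=O)C[C@H]1O[Si](C)(C)C(C)(C)C | intermediate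
20 | 7α-hydroxy-7β-methyl 5α-silyl ether, C3a=C4 alkene, acetonide | CC(C)C1=C2C[C@]3(C)OC(C)(C)O[C@@H]3[C@H]2C[C@@](C)(O)C[C@H]1O[Si](C)(C)C(C)(C)C | intermediate
21 | 5α,7α-diol, C3a=C4 alkene, acetonide | CC(C)C1=C2C[C@]3(C)OC(C)(C)O[C@@H]3[C@H]2C[C@@](C)(O)C[C@H]1O | intermediate
22 | enone C3a=C4–C5=O, 7α-hydroxy-7β-methyl, acetonide | CC(C)C1=C2C[C@]3(C)OC(C)(C)O[C@@H]3[C@H]2C[C@@](C)(O)CC1=O | intermediate
23 | lithium C4=C5 enolate of 24 (not isolated) | CC(C)C=1[C@@H]2C[C@]3(C)OC(C)(C)O[C@@H]3[C@H]2C[C@@](C)(O)CC=1O[Li] | intermediate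
24 | trans-fused C5 ketone, 3aα-H, 8aβ-H, 4α-isopropyl, 7α-hydroxy-7β-methyl, acetonide | CC(C)[C@H]1[C@@H]2C[C@]3(C)OC(C)(C)O[C@@H]3[C@H]2C[C@@](C)(O)CC1=O | intermediate
25 | 5β,7α-diol, 4α-isopropyl, trans-fused, acetonide | CC(C)[C@H]1[C@@H]2C[C@]3(C)OC(C)(C)O[C@@H]3[C@H]2C[C@@](C)(O)C[C@@H]1O | intermediate
26 | 4-hydroxybenzoic acid | OC(=O)c1ccc(O)cc1 | starting material
27 | tert-butyldimethylsilyl 4-(tert-butyldimethylsilyloxy)benzoate (not isolated) | CC(C)(C)[Si](C)(C)OC(=O)c1ccc(O[Si](C)(C)C(C)(C)C)cc1 | intermediate
28 | 4-(tert-butyldimethylsilyloxy)benzoic acid | OC(=O)c1ccc(O[Si](C)(C)C(C)(C)C)cc1 | intermediate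
29 | 5β-[4-(tert-butyldimethylsilyloxy)benzoate] of 25 | CC(C)[C@H]1[C@@H]2C[C@]3(C)OC(C)(C)O[C@@H]3[C@H]2C[C@@](C)(O)C[C@@H]1OC(=O)c1ccc(O[Si](C)(C)C(C)(C)C)cc1 | intermediate
30 | 1β,2β,7α-triol 5β-ester | CC(C)[C@H]1[C@@H]2C[C@](C)(O)[C@H](O)[C@H]2C[C@@](C)(O)C[C@@H]1OC(=O)c1ccc(O[Si](C)(C)C(C)(C)C)cc1 | intermediate
31 | 1β,2β-cyclic thionocarbonate of 30 | CC(C)[C@H]1[C@@H]2C[C@]3(C)OC(=S)O[C@@H]3[C@H]2C[C@@](C)(O)C[C@@H]1OC(=O)c1ccc(O[Si](C)(C)C(C)(C)C)cc1 | intermediate
32 | C1=C2 alkene, 7α-hydroxy, 5β-ester | CC(C)[C@H]1[C@@H]2CC(C)=C[C@H]2C[C@@](C)(O)C[C@@H]1OC(=O)c1ccc(O[Si](C)(C)C(C)(C)C)cc1 | intermediate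
33 | 1α,2α-epoxide, aryl silyl ether of the target | CC(C)[C@H]1[C@@H]2C[C@@]3(C)O[C@H]3[C@H]2C[C@@](C)(O)C[C@@H]1OC(=O)c1ccc(O[Si](C)(C)C(C)(C)C)cc1 | intermediate
34 | CNP0245441.1 | CC(C)[C@H]1[C@@H]2C[C@@]3(C)O[C@H]3[C@H]2C[C@@](C)(O)C[C@@H]1OC(=O)c1ccc(O)cc1 | target

**Step count**

Total: 23 steps. Longest linear sequence: 21 steps (steps 1–9, 11–16 and 18–23); steps 10 and 17 are one-step branches.

**Steps most likely to fail**

1. Step 11 (key step). The unsubstituted silyloxyallyl cation may oligomerise or transfer its silyl group before it is trapped, the acid-sensitive dienol ether may be desilylated faster than it is alkylated, and bonding may stop after the first C–C bond. Fallback, setting out from 14: an iron-carbonyl-mediated [4+3] cycloaddition with 1,1,3,3-tetrabromoacetone (Fe2(CO)9, benzene, 50 °C) uses a bromine-stabilised, iron-bound oxyallyl species under neutral aprotic conditions and should give the 6,8-dibromo cycloadduct F1. Radical debromination (n-Bu3SnH, AIBN, benzene, 80 °C), chosen because it passes through no enolate that could expel the C5 silyloxy group, then comes back to the route at 19.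

2. Step 12. Facial selectivity of the methyl addition may be poor if the seven-membered ring does not hold the 5α-silyloxy group pseudoaxial. Fallback, setting out from 19: the silyl group is removed first (HF·pyridine, THF, 0 °C) to give the 5α-hydroxy C7 ketone F2. Excess MeMgBr (CH2Cl2–Et2O, −78 °C) is then added, so that the magnesium alkoxide on the 5α-oxygen chelates the C7 carbonyl, occupies the α face and forces methyl delivery from the β face. This replaces steric control by chelate control and comes back to the route at 21.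

3. Step 22. Oxygen delivery from the remote tertiary hydroxyl may be slow or unselective, and the strained vanadium-bound epoxide may rearrange. Fallback, setting out from 32: the tertiary hydroxyl is masked (Et3SiOTf, 2,6-lutidine, CH2Cl2) to give the C7 triethylsilyl ether F3. An external electrophile should then add on the β face, where C8a carries only hydrogen while C8 shields the α face. NBS in THF–H2O should therefore give the 1β-bromo-2α-hydroxy bromohydrin F4 by anti attack of water at the tertiary C2. DBU (CH2Cl2, rt) closes it with inversion at C1 to the 1α,2α-epoxide bis-silyl ether F5, and fluoride under the conditions of step 23 removes both silyl groups, so the sequence comes back to the route at 34.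

**Further compounds**

F1 | step 11 | 6,8-dibromo derivative of cycloadduct 19 | CC(C)C1=C2C[C@]3(C)OC(C)(C)O[C@@H]3[C@H]2C(Br)C(=O)C(Br)[C@H]1O[Si](C)(C)C(C)(C)C
F2 | step 12 | 5α-hydroxy C7 ketone (desilylated 19) | CC(C)C1=C2C[C@]3(C)OC(C)(C)O[C@@H]3[C@H]2CC(=O)C[C@H]1O
F3 | step 22 | C7 triethylsilyl ether of alkene 32 | CC(C)[C@H]1[C@@H]2CC(C)=C[C@H]2C[C@@](C)(O[Si](CC)(CC)CC)C[C@@H]1OC(=O)c1ccc(O[Si](C)(C)C(C)(C)C)cc1
F4 | step 22 | 1β-bromo-2α-hydroxy bromohydrin of F3 | CC(C)[C@H]1[C@@H]2C[C@@](C)(O)[C@H](Br)[C@H]2C[C@@](C)(O[Si](CC)(CC)CC)C[C@@H]1OC(=O)c1ccc(O[Si](C)(C)C(C)(C)C)cc1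
F5 | step 22 | 1α,2α-epoxide with C7 triethylsilyl ether and aryl silyl ether | CC(C)[C@H]1[C@@H]2C[C@@]3(C)O[C@H]3[C@H]2C[C@@](C)(O[Si](CC)(CC)CC)C[C@@H]1OC(=O)c1ccc(O[Si](C)(C)C(C)(C)C)cc1
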